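Ring B is disconnected at C1'–C6', treating the pyrogallol ring as the aromatic tautomer of a 6-methyl-2,3,4-trioxocyclohexane-1-carboxylate. The key step closes ring B by an intramolecular Michael addition. The ester-flanked carbon C1' of an open-chain aryl (E)-3,5-dioxooct-6-enoate, which already carries ring A through its C4–O ester bond, attacks the methyl-bearing enone terminus C6'. The result is a cyclohexane-1,3-dione in which C3' is a methylene between the C2' and C4' carbonyls. Acidified by both, C3' is then oxidized to a ketone, and ring B aromatizes by tautomerization alone, without any dehydrogenation.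

Key step: step 3

Remarks on the chemistry:
- Numbering: ring A is the methyl benzoate ring (C1 carries CO2Me, C2 the free OH, C4 the ester oxygen). Ring B is C1'–C6' (C1' carries the carboxyl, C2'–C4' the three oxygens, C6' the methyl).
- Assumption: the cyclized dione, its diazo derivative and the trione are racemic. The SMILES show one enantiomer of the trans pair; both centres vanish on aromatization and the target is achiral.
- The C2 hydroxyl of ring A is carried unprotected. It is hydrogen-bonded to the ester carbonyl and flanked on both sides, so it should remain a spectator.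
- The open-chain aryl ester is an activated ester of a 1,3,5-tricarbonyl chain. It is therefore made with excess phenol, not stored, and cyclized cold.

Step 1
Reactants: 1 2,2,6-trimethyl-4H-1,3-dioxin-4-one; 2 (E)-but-2-enoyl chloride (crotonoyl chloride)
Product: 4 2,2-dimethyl-6-[(3E)-2-oxopent-3-en-1-yl]-4H-1,3-dioxin-4-one, via lithium dienolate 3 (not isolated)
Conditions: 1 (2.1 equiv), LiN(iPr)2 (2.1 equiv), THF, −78 °C; then 2 (1.0 equiv), −78 °C; AcOH quench
Reagents that add atoms: none
Why: Kinetic deprotonation of the 6-methyl group gives the cross-conjugated lithium dienolate, which is acylated at its exocyclic gamma-carbon by the acid chloride at −78 °C (vinylogous Claisen-type C-acylation); the second equivalent of dienolate absorbs the acidic proton of the product, no stereocentre is formed and the (E)-alkene of 2 is carried through unchanged.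

Step 2
Reactants: 4 2,2-dimethyl-6-[(3E)-2-oxopent-3-en-1-yl]-4H-1,3-dioxin-4-one; 5 methyl 2,4-dihydroxy-3,6-dimethylbenzoate (atraric acid)
Product: 7 3-hydroxy-4-(methoxycarbonyl)-2,5-dimethylphenyl (6E)-3,5-dioxooct-6-enoate, via acylketene 6 (not isolated)
Conditions: 5 (3 equiv), PhMe, 110 °C, short heating; product used at once
Reagents that add atoms: none
Why: Heating causes a retro-hetero-Diels–Alder loss of acetone from the dioxinone, and the acylketene adds the O–H of the freer, non-chelated C4 hydroxyl of 5 (acylketene trapping by a phenol); the excess of phenol is meant to outrun capture of the ketene by its own enolized ketone.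

Step 3
Reactants: 7 3-hydroxy-4-(methoxycarbonyl)-2,5-dimethylphenyl (6E)-3,5-dioxooct-6-enoate
Product: 8 3-hydroxy-4-(methoxycarbonyl)-2,5-dimethylphenyl (1RS,6SR)-6-methyl-2,4-dioxocyclohexane-1-carboxylate
Conditions: 1,8-diazabicyclo[5.4.0]undec-7-ene (DBU, 1.5 equiv), CH2Cl2, −20 °C to rt; cold 1 M HCl work-up
Reagents that add atoms: none
Why: The amidine deprotonates the tricarbonyl chain reversibly, and the enolate centred on C1' (whose acidity the electron-poor aryl ester should bring close to that of the C3' methylene) adds through carbon to C6' of the s-trans enone; the new enolate is protonated at C5' and the ring ends as the amidinium salt of a vinylogous acid. The closest known reaction is the base-mediated intramolecular Michael addition of a beta-keto ester to an enone, the ring-closing counterpart of the classical Michael–Claisen assembly of 5-substituted cyclohexane-1,3-diones. Ring B closes in the 6-endo-trig mode at the enone (enolendo for the donor), which is the only carbon closure available because attack from C3' would need a four-membered ring. C6' is formed without facial bias and is racemic, while C1' stays acidic and should settle trans to the C6' methyl with both substituents equatorial; neither centre survives into the target. The step needs carbon rather than oxygen cyclization and must spare the aryl ester: the oxygen adduct (a dihydropyranone from the C2' enol oxygen) can reopen by beta-elimination, whereas the carbocycle is removed from the equilibrium as a stabilized enolate. Intramolecular O-acylation, which would expel ring A and leave a 4-hydroxy-2-pyrone, is the main threat and is restrained only by the non-nucleophilic base, the low temperature and the deactivation of the ester carbonyl within the C1' enolate.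

Step 4
Reactants: 8 3-hydroxy-4-(methoxycarbonyl)-2,5-dimethylphenyl (1RS,6SR)-6-methyl-2,4-dioxocyclohexane-1-carboxylate
Product: 9 3-hydroxy-4-(methoxycarbonyl)-2,5-dimethylphenyl (1RS,6SR)-3-diazo-6-methyl-2,4-dioxocyclohexane-1-carboxylate
Conditions: 4-AcNHC6H4SO2N3 (1.1 equiv), Et3N (1.2 equiv), MeCN, 0 °C to rt
Reagents that add atoms: 4-acetamidobenzenesulfonyl azide, CC(=O)Nc1ccc(cc1)S(=O)(=O)N=[N+]=[N-]
Why: Regitz diazo transfer: the enolate of the cyclic 1,3-dione attacks the terminal nitrogen of the sulfonyl azide and the triazene collapses to the 2-diazo-1,3-dione and the sulfonamide, C3' being the only carbon with two exchangeable hydrogens between two ketones (C1' is a methine), so the C1' and C6' centres are not touched.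

Step 5
Reactants: 9 3-hydroxy-4-(methoxycarbonyl)-2,5-dimethylphenyl (1RS,6SR)-3-diazo-6-methyl-2,4-dioxocyclohexane-1-carboxylate
Product: 11 3-hydroxy-4-(methoxycarbonyl)-2,5-dimethylphenyl 2,3,4-trihydroxy-6-methylbenzoate (CNP0249278.0), via trione 10 (not isolated)
Conditions: dimethyldioxirane (DMDO, 1.0 equiv), acetone, −20 to 0 °C; evaporate; AcOH (cat.), degassed EtOAc, rt, argon
Reagents that add atoms: dimethyldioxirane, CC1(C)OO1
Why: The dioxirane transfers an oxygen atom to the nucleophilic diazo carbon with loss of dinitrogen (the known oxidation of 2-diazo-1,3-diones to vicinal triones); the trione then enolizes toward C1' and C5' and a final acid-assisted proton shift from C6' to the C3' oxygen (keto–enol tautomerization) should give the aromatic pyrogallol, erasing both stereocentres.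

Compound list
1 | 2,2,6-trimethyl-4H-1,3-dioxin-4-one | CC1=CC(=O)OC(C)(C)O1 | starting material
2 | (E)-but-2-enoyl chloride (crotonoyl chloride) | C/C=C/C(Cl)=O | starting material
3 | lithium 2,2-dimethyl-6-methylidene-6H-1,3-dioxin-4-olate (lithium dienolate of 1) | [Li+].[O-]C1=CC(=C)OC(C)(C)O1 | intermediate
4 | 2,2-dimethyl-6-[(3E)-2-oxopent-3-en-1-yl]-4H-1,3-dioxin-4-one | CC1(C)OC(=O)C=C(CC(=O)/C=C/C)O1 | intermediate
5 | methyl 2,4-dihydroxy-3,6-dimethylbenzoate (atraric acid) | COC(=O)c1c(C)cc(O)c(C)c1O | starting material
6 | (6E)-octa-1,6-diene-1,3,5-trione (acylketene) | O=C=CC(=O)CC(=O)/C=C/C | intermediate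
7 | 3-hydroxy-4-(methoxycarbonyl)-2,5-dimethylphenyl (6E)-3,5-dioxooct-6-enoate | COC(=O)c1c(C)cc(OC(=O)CC(=O)CC(=O)/C=C/C)c(C)c1O | intermediate
8 | 3-hydroxy-4-(methoxycarbonyl)-2,5-dimethylphenyl (1RS,6SR)-6-methyl-2,4-dioxocyclohexane-1-carboxylate (trans, racemic; one enantiomer drawn) | COC(=O)c1c(C)cc(OC(=O)[C@H]2[C@H](C)CC(=O)CC2=O)c(C)c1O | intermediate
9 | 3-hydroxy-4-(methoxycarbonyl)-2,5-dimethylphenyl (1RS,6SR)-3-diazo-6-methyl-2,4-dioxocyclohexane-1-carboxylate (trans, racemic; one enantiomer drawn) | COC(=O)c1c(C)cc(OC(=O)[C@H]2[C@H](C)CC(=O)C(=[N+]=[N-])C2=O)c(C)c1O | intermediate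
10 | 3-hydroxy-4-(methoxycarbonyl)-2,5-dimethylphenyl (1RS,6SR)-6-methyl-2,3,4-trioxocyclohexane-1-carboxylate (trans, racemic; one enantiomer drawn) | COC(=O)c1c(C)cc(OC(=O)[C@H]2[C@H](C)CC(=O)C(=O)C2=O)c(C)c1O | intermediate
11 | 3-hydroxy-4-(methoxycarbonyl)-2,5-dimethylphenyl 2,3,4-trihydroxy-6-methylbenzoate (CNP0249278.0; achiral) | COC(=O)c1c(C)cc(OC(=O)c2c(C)cc(O)c(O)c2O)c(C)c1O | target

Total step count: 5
Longest linear sequence: 5 steps (1 → 4 → 7 → 8 → 9 → 11)

Steps most likely to fail

Step 3 (key step). Intramolecular O-acylation may outrun carbon–carbon bond formation: the enolate oxygen at C4' can displace the ring A phenoxide from the activated aryl ester and end in a 4-hydroxy-2-pyrone. The reaction may also stall at the oxygen-cyclized dihydropyranone. In the fallback ring B would be built before ring A is attached. tert-Butyl methyl malonate and (E)-pent-3-en-2-one would be combined under KOC(CH3)3 in tert-butanol, first to the Michael adduct tert-butyl methyl 2-(4-oxopentan-2-yl)propanedioate F1 (not isolated). Claisen closure of the methyl ketone onto the methyl ester would then give tert-butyl (1RS,6SR)-6-methyl-2,4-dioxocyclohexane-1-carboxylate F2. F2 would be heated with atraric acid 5 in xylene at about 135 °C, so that loss of tert-butanol generates the cyclic alpha-oxoketene, which the C4 hydroxyl of 5 traps. This fallback sets out from compound 5 and comes back to the route at compound 8.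

Step 2. Capture of acylketene 6 by its own enolized C5 carbonyl, or thermal re-ionization of the aryl ester once formed, may compete with the bimolecular addition of the hindered, electron-poor phenol. Both processes drain material into a pyrone. In the fallback ring A would be attached before the C5 carbonyl exists. Dioxinone 1 and atraric acid 5 would be heated in xylene to give 3-hydroxy-4-(methoxycarbonyl)-2,5-dimethylphenyl 3-oxobutanoate F3, since acetylketene has no internal trap. F3 would be deprotonated three times (LiN(iPr)2, 3.2 equiv, THF, −78 °C) and acylated at its terminal methyl carbon with (E)-N-methoxy-N-methylbut-2-enamide (C/C=C/C(=O)N(C)OC). The chelated tetrahedral adduct should release the enone only on acidic quench. This fallback sets out from compounds 1 and 5 and comes back at compound 7.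

Step 5. Over-oxidation may occur: the dioxirane can attack the pyrogallol as soon as tautomerization produces it, or hydroxylate the strongly enolized C1' position of the trione. In the fallback the C3' oxygen would come from cleavage of a carbon–carbon double bond instead of from the diazo compound. Dione 8 would be condensed with N,N-dimethylformamide dimethyl acetal (PhMe, rt) to 3-hydroxy-4-(methoxycarbonyl)-2,5-dimethylphenyl (1RS,6SR)-3-[(dimethylamino)methylidene]-6-methyl-2,4-dioxocyclohexane-1-carboxylate F4. The enamine double bond of F4 would be cleaved by singlet oxygen (O2, 5,10,15,20-tetraphenylporphyrin, visible light, CH2Cl2, −40 °C), releasing N,N-dimethylformamide. The oxidant would be purged before warming. This fallback sets out from compound 8 and comes back at trione 10, which tautomerizes to 11 as in step 5.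

Further compounds
F1 | step 3 | tert-butyl methyl 2-(4-oxopentan-2-yl)propanedioate (mixture of diastereomers, not isolated) | COC(=O)C(C(C)CC(C)=O)C(=O)OC(C)(C)C
F2 | step 3 | tert-butyl (1RS,6SR)-6-methyl-2,4-dioxocyclohexane-1-carboxylate (trans, racemic; one enantiomer drawn) | CC(C)(C)OC(=O)[C@H]1[C@H](C)CC(=O)CC1=O
F3 | step 2 | 3-hydroxy-4-(methoxycarbonyl)-2,5-dimethylphenyl 3-oxobutanoate | COC(=O)c1c(C)cc(OC(=O)CC(C)=O)c(C)c1O
F4 | step 5 | 3-hydroxy-4-(methoxycarbonyl)-2,5-dimethylphenyl (1RS,6SR)-3-[(dimethylamino)methylidene]-6-methyl-2,4-dioxocyclohexane-1-carboxylate (trans, racemic; one enantiomer drawn) | COC(=O)c1c(C)cc(OC(=O)[C@H]2[C@H](C)CC(=O)C(=CN(C)C)C2=O)c(C)c1O
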